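**Assumptions.** Briarane numbering (C1–C20) is used for all intermediates. β is the face of the six-membered ring that carries the C15 methyl; α is the face that carries C2 and the epoxide. Stereodescriptors were derived by hand from the target SMILES. The route has not been run; selectivities are predictions.

## Retrosynthetic overview

1. The ten-membered ring is closed last by an intramolecular Nozaki–Hiyama–Kishi (NHK) reaction at C2–C3, which also sets C2.
2. The γ-lactone comes from an intermolecular NHK at C6–C7 with a (1E,3Z)-iodo/bromo-diene linchpin (C3–C6, C16), followed by lactonization.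
3. The C7–C9/C17–C19 array comes from a C9 aldehyde plus ethyl diazoacetate (C8, C7), oxidation to an α-keto ester, and a chelation-controlled Reformatsky reaction (C17–C19).
4. Ring A substituents come from an epoxy enone by conjugate vinylation, methylation and kinetic protonation.
5. The epoxy enone comes from benzoic acid: Birch reductive methylation, then a catalytic asymmetric hydroxyl-directed epoxidation that desymmetrizes the dienyl methanol, setting C1, C13 and C14 and installing the natural epoxide at step 3. Ring order: six-membered ring, epoxide, γ-lactone, ten-membered ring.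

## Route

**Step 1**
Reactants: 1 benzoic acid
Product: 2 1-methylcyclohexa-2,5-diene-1-carboxylic acid
Conditions: Li, NH3(l)/THF, −78 °C; then MeI; H3O+
Reagents that add atoms: iodomethane, CI
Why: Birch reductive alkylation; the dianion is methylated at the carboxyl-bearing carbon, giving the C1 quaternary carbon with C15 and C2 (no stereocenter yet, Cs-symmetric).

**Step 2**
Reactants: 2
Product: 3 (1-methylcyclohexa-2,5-dien-1-yl)methanol
Conditions: LiAlH4, Et2O, 0 °C
Reagents that add atoms: none
Why: Hydride reduction of the acid to the primary alcohol; the skipped diene is inert.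

**Step 3 (key step)**
Reactants: 3
Product: 4 [(1R,2S,6S)-2-methyl-7-oxabicyclo[4.1.0]hept-3-en-2-yl]methanol (mono-epoxide, epoxide cis to CH2OH)
Conditions: VO(Oi-Pr)3 (2 mol %), chiral C2-symmetric bishydroxamic acid ligand (4 mol %), cumene hydroperoxide (1.1 equiv), toluene, 0 °C
Reagents that add atoms: cumene hydroperoxide, CC(C)(OO)c1ccccc1 (one O)
Why: Proposed new method: the vanadate ester of the homoallylic OH delivers peroxide oxygen to the ring face cis to CH2OH, and the chiral ligand selects one of the two enantiotopic ring alkenes, setting C1, C13 and C14 at once (the wrong enantiomer is drained to bis-epoxide, raising ee); closest known reaction is vanadium–bishydroxamic acid asymmetric epoxidation of acyclic homoallylic alcohols and the desymmetrizing epoxidation of divinyl carbinols.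

**Step 4**
Reactants: 4
Product: 5 TBS ether of 4
Conditions: TBSCl, imidazole, DMF, rt
Reagents that add atoms: tert-butyldimethylsilyl chloride, CC(C)(C)[Si](C)(C)Cl
Why: Standard silylation; the bulky CH2OTBS group later shields the α-face.

**Step 5**
Reactants: 5
Product: 6 (1R,5S,6R)-5-{[(tert-butyldimethylsilyl)oxy]methyl}-5-methyl-7-oxabicyclo[4.1.0]hept-3-en-2-one (13α,14α-epoxy-10-en-12-one)
Conditions: CrO3, 3,5-dimethylpyrazole, CH2Cl2, −20 °C
Reagents that add atoms: chromium trioxide, O=[Cr](=O)=O (one O)
Why: Allylic oxidation; C12 is the only allylic CH2 (the other allylic position is the quaternary C1), so a single enone results.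

**Step 6**
Reactants: 6
Product: 7 2-O-TBS-13α,14α-epoxy-10β-vinyl-11α-methyl-12-ketone
Conditions: CH2=CHMgBr, CuBr·SMe2 (20 mol %), THF, −78 to −40 °C; then MeI, DMPU, −40 to 0 °C
Reagents that add atoms: vinylmagnesium bromide, C=C[Mg]Br; iodomethane, CI
Why: Copper-catalysed conjugate addition with enolate alkylation; vinyl adds to C10 anti to CH2OTBS and the α-epoxide (β-face), and MeI enters anti to the new vinyl group (the C11 configuration is reset in step 7).

**Step 7**
Reactants: 7
Product: 8 11β-methyl epimer of 7 (10β-vinyl and 11β-methyl cis)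
Conditions: LDA, THF, −78 to −20 °C; then AcOH, −78 °C
Reagents that add atoms: none
Why: Kinetic protonation of the C11 enolate; A(1,2) strain with the enolate methyl pushes the C10 vinyl pseudoaxial (β), so the proton arrives axially from the α-face and gives the contra-thermodynamic cis 10,11 relationship.

**Step 8**
Reactants: 8
Product: 9 C9 aldehyde (10β-formyl, otherwise as 8)
Conditions: O3, CH2Cl2, −78 °C; then PPh3
Reagents that add atoms: ozone, [O-][O+]=O (one O)
Why: Ozonolysis of the only alkene present; neutral reductive work-up protects the C10 and C11 stereocenters.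

**Step 9**
Reactants: 9; 10 ethyl diazoacetate
Product: 11 (9R)-β-hydroxy-α-diazo ester (C9–OH, C8=N2, C7 ethyl ester)
Conditions: 10, Bu2Mg (cat.), ProPhenol ligand (cat., matched enantiomer), THF, −20 °C
Reagents that add atoms: none beyond reactant 10
Why: Catalytic asymmetric diazoacetate aldol addition; the catalyst reinforces the Felkin–Anh preference (attack anti to quaternary C1), which I calculate gives 9R.

**Step 10**
Reactants: 11
Product: 12 (9R)-β-hydroxy-α-keto ester (C8 ketone)
Conditions: dimethyldioxirane, acetone, 0 °C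
Reagents that add atoms: dimethyldioxirane, CC1(C)OO1 (one O)
Why: Dioxirane oxidation of the diazo carbon to a ketone with loss of N2; no alkene is present, and the crude product is used at once to avoid enediol isomerization.

**Step 11**
Reactants: 12; 13 tert-butyl 2-bromopropanoate (racemic)
Product: 14 (8R,9R)-tertiary alcohol bearing the C7 ethyl ester and the C17(Me)–C19 tert-butyl ester (C17 mixture)
Conditions: Zn (activated), 13 (3 equiv), THF, 0 °C
Reagents that add atoms: none beyond reactant 13
Why: Reformatsky addition to the highly electrophilic α-keto ester (the hindered C12 ketone is spared); the C9 zinc alkoxide chelates the C8 carbonyl and the enolate attacks from the C9–H side, giving 8R (Cram-chelate model).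

**Step 12**
Reactants: 14
Product: 15 tetraol (C7 CH2OH, 8-OH, 9-OH, 12β-OH)
Conditions: NaBH4, EtOH–THF, 0 °C to rt
Reagents that add atoms: none
Why: Borohydride reduces the C12 ketone from the α-face (anti to the syn-axial C10 side chain), giving 12β-OH trans to the epoxide, and reduces the hydroxyl-activated α-hydroxy ethyl ester while the tert-butyl ester survives (as in the selective reduction of malate diesters).

**Step 13**
Reactants: 15
Product: 16 α-hydroxy aldehyde (C7 aldehyde; 8-OH, 9-OH, 12-OH free)
Conditions: TEMPO (cat.), NCS, Bu4NCl, CH2Cl2/aq. NaHCO3–K2CO3 (pH 8.6), rt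
Reagents that add atoms: none
Why: Oxoammonium oxidation selective for the only primary alcohol; these conditions avoid glycol cleavage, and the aldehyde cannot enolize because C8 is fully substituted.

**Step 14**
Reactants: 16
Product: 17 9,12-diacetate aldehyde
Conditions: Ac2O, pyridine, DMAP (cat.), CH2Cl2, 0 °C to rt
Reagents that add atoms: acetic anhydride, CC(=O)OC(C)=O
Why: Acylation of the two secondary alcohols; the tertiary 8-OH is left free, and both acetates of the target are installed in one operation.

**Step 15**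
Reactants: 18 propargyl alcohol
Product: 19 tert-butyl(diphenyl)(prop-2-yn-1-yloxy)silane
Conditions: TBDPSCl, imidazole, CH2Cl2, rt
Reagents that add atoms: tert-butyldiphenylsilyl chloride, CC(C)(C)[Si](Cl)(c1ccccc1)c1ccccc1
Why: Standard silylation; TBDPS survives the later acid step that removes TBS.

**Step 16**
Reactants: 19
Product: 20 (Z)-2-{[(tert-butyldiphenylsilyl)oxy]methyl}-3-[dimethyl(phenyl)silyl]prop-2-enal
Conditions: Me2PhSiH, CO (20 atm), Rh4(CO)12 (cat.), Et3N, benzene, 100 °C
Reagents that add atoms: dimethylphenylsilane, C[SiH](C)c1ccccc1; carbon monoxide, [C-]#[O+]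
Why: Rhodium-catalysed silylformylation of a terminal alkyne; syn addition puts CHO (C4) on the internal carbon and Si on C6 cis to it, which fixes the C5=C6 geometry.

**Step 17**
Reactants: 20
Product: 21 (1E,3Z)-4-bromo-1-[dimethyl(phenyl)silyl]-2-{[(tert-butyldiphenylsilyl)oxy]methyl}buta-1,3-diene
Conditions: [Ph3PCH2Br]Br, KOt-Bu, THF, −78 °C
Reagents that add atoms: (bromomethyl)triphenylphosphonium bromide, BrC[P+](c1ccccc1)(c1ccccc1)c1ccccc1.[Br-]
Why: Z-selective Wittig bromo-olefination with a non-stabilized ylide sets the C3=C4 cis alkene.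

**Step 18**
Reactants: 21
Product: 22 (1E,3Z)-4-bromo-1-iodo-2-{[(tert-butyldiphenylsilyl)oxy]methyl}buta-1,3-diene (I cis to C4; Br cis to C5)
Conditions: NIS, MeCN, 0 °C
Reagents that add atoms: N-iodosuccinimide, O=C1CCC(=O)N1I
Why: Ipso-iododesilylation of the vinylsilane with retention of geometry.

**Step 19**
Reactants: 17; 22
Product: 23 (7S)-allylic alcohol (C6–C7 bond formed; tert-butyl ester, C3 vinyl bromide and 2-O-TBS intact)
Conditions: CrCl2 (4 equiv), NiCl2 (1 mol %), DMSO, rt
Reagents that add atoms: none beyond reactant 22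
Why: Nozaki–Hiyama–Kishi coupling, selective for the vinyl iodide over the vinyl bromide and for the aldehyde over esters; Felkin–Anh addition (8-OH anti to the nucleophile, larger C9 branch inside, non-chelating DMSO) is expected to give 7S.

**Step 20**
Reactants: 23
Product: 24 γ-lactone primary alcohol (C7–O–C19 lactone, 17R methyl, C2 CH2OH free, 16-O-TBDPS)
Conditions: CSA (0.2 equiv), CH2Cl2–MeOH, rt; then DBU, PhMe, rt (telescoped)
Reagents that add atoms: none
Why: Acid-catalysed lactonization of the γ-hydroxy tert-butyl ester with concurrent cleavage of the primary TBS ether, then base equilibration of the enolizable C17 to the more stable epimer (Me-18 anti to the bulky C9 substituent, cis to 8-OH).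

**Step 21**
Reactants: 24
Product: 25 C2 aldehyde
Conditions: Dess–Martin periodinane, NaHCO3, CH2Cl2, rt
Reagents that add atoms: none
Why: Oxidation of the only primary or secondary alcohol; the tertiary 8-OH is inert and the aldehyde is non-enolizable.

**Step 22**
Reactants: 25
Product: 26 16-O-TBDPS derivative of the target (ten-membered ring closed, 2S-OH)
Conditions: CrCl2 (10 equiv), NiCl2 (10 mol %), DMSO–THF, 2 mM, rt to 40 °C
Reagents that add atoms: none
Why: Intramolecular Nozaki–Hiyama–Kishi macrocyclization with retention of the Z-alkenyl geometry; the aldehyde H tucks under the ring, so the tethered alkenyl-chromium attacks from the C10 side and gives 2S.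

**Step 23**
Reactants: 26
Product: 27 target
Conditions: TBAF, AcOH (1:1), THF, 0 °C to rt
Reagents that add atoms: none
Why: Buffered fluoride desilylation frees 16-OH without acetate migration or epoxide opening.

## Compound list

1 | benzoic acid | O=C(O)c1ccccc1 | starting material
2 | 1-methylcyclohexa-2,5-diene-1-carboxylic acid | CC1(C(=O)O)C=CCC=C1 | intermediate
3 | (1-methylcyclohexa-2,5-dien-1-yl)methanol | CC1(CO)C=CCC=C1 | intermediate
4 | [(1R,2S,6S)-2-methyl-7-oxabicyclo[4.1.0]hept-3-en-2-yl]methanol | OC[C@]1(C)C=CC[C@@H]2O[C@H]12 | intermediate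
5 | TBS ether of 4 | CC(C)(C)[Si](C)(C)OC[C@]1(C)C=CC[C@@H]2O[C@H]12 | intermediate
6 | (1R,5S,6R)-5-(TBS-oxymethyl)-5-methyl-7-oxabicyclo[4.1.0]hept-3-en-2-one | CC(C)(C)[Si](C)(C)OC[C@]1(C)C=CC(=O)[C@@H]2O[C@H]12 | intermediate
7 | 13α,14α-epoxy-10β-vinyl-11α-methyl-12-ketone, 2-O-TBS | CC(C)(C)[Si](C)(C)OC[C@]1(C)[C@@H](C=C)[C@H](C)C(=O)[C@@H]2O[C@H]12 | intermediate
8 | 11β-methyl epimer of 7 | CC(C)(C)[Si](C)(C)OC[C@]1(C)[C@@H](C=C)[C@@H](C)C(=O)[C@@H]2O[C@H]12 | intermediate
9 | 10β-formyl ketone (C9 aldehyde) | CC(C)(C)[Si](C)(C)OC[C@]1(C)[C@@H](C=O)[C@@H](C)C(=O)[C@@H]2O[C@H]12 | intermediate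
10 | ethyl diazoacetate | CCOC(=O)C=[N+]=[N-] | starting material
11 | (9R)-β-hydroxy-α-diazo ethyl ester | CC(C)(C)[Si](C)(C)OC[C@]1(C)[C@@H]([C@@H](O)C(=[N+]=[N-])C(=O)OCC)[C@@H](C)C(=O)[C@@H]2O[C@H]12 | intermediate
12 | (9R)-β-hydroxy-α-keto ethyl ester | CC(C)(C)[Si](C)(C)OC[C@]1(C)[C@@H]([C@@H](O)C(=O)C(=O)OCC)[C@@H](C)C(=O)[C@@H]2O[C@H]12 | intermediate
13 | tert-butyl 2-bromopropanoate (racemic) | CC(Br)C(=O)OC(C)(C)C | starting material
14 | (8R,9R) Reformatsky adduct, C17 mixture | CC(C)(C)[Si](C)(C)OC[C@]1(C)[C@@H]([C@@H](O)[C@@](O)(C(=O)OCC)C(C)C(=O)OC(C)(C)C)[C@@H](C)C(=O)[C@@H]2O[C@H]12 | intermediate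
15 | tetraol (C7 CH2OH; 8-, 9-, 12β-OH) | CC(C)(C)[Si](C)(C)OC[C@]1(C)[C@@H]([C@@H](O)[C@@](O)(CO)C(C)C(=O)OC(C)(C)C)[C@@H](C)[C@@H](O)[C@@H]2O[C@H]12 | intermediate
16 | C7 aldehyde triol | CC(C)(C)[Si](C)(C)OC[C@]1(C)[C@@H]([C@@H](O)[C@@](O)(C=O)C(C)C(=O)OC(C)(C)C)[C@@H](C)[C@@H](O)[C@@H]2O[C@H]12 | intermediate
17 | 9,12-diacetate C7 aldehyde | CC(C)(C)[Si](C)(C)OC[C@]1(C)[C@@H]([C@@H](OC(C)=O)[C@@](O)(C=O)C(C)C(=O)OC(C)(C)C)[C@@H](C)[C@@H](OC(C)=O)[C@@H]2O[C@H]12 | intermediate
18 | propargyl alcohol | C#CCO | starting material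
19 | tert-butyl(diphenyl)(prop-2-yn-1-yloxy)silane | C#CCO[Si](c1ccccc1)(c1ccccc1)C(C)(C)C | intermediate
20 | (Z)-2-(TBDPS-oxymethyl)-3-[dimethyl(phenyl)silyl]prop-2-enal | C[Si](C)(c1ccccc1)/C=C(CO[Si](c1ccccc1)(c1ccccc1)C(C)(C)C)\C=O | intermediate
21 | (1E,3Z)-4-bromo-1-[dimethyl(phenyl)silyl]-2-(TBDPS-oxymethyl)buta-1,3-diene | C[Si](C)(c1ccccc1)/C=C(CO[Si](c1ccccc1)(c1ccccc1)C(C)(C)C)\C=C/Br | intermediate
22 | (1E,3Z)-4-bromo-1-iodo-2-(TBDPS-oxymethyl)buta-1,3-diene | I/C=C(CO[Si](c1ccccc1)(c1ccccc1)C(C)(C)C)\C=C/Br | intermediate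
23 | (7S) NHK adduct, C17 mixture | CC(C)(C)[Si](C)(C)OC[C@]1(C)[C@@H]([C@@H](OC(C)=O)[C@@](O)([C@@H](O)/C=C(CO[Si](c3ccccc3)(c3ccccc3)C(C)(C)C)\C=C/Br)C(C)C(=O)OC(C)(C)C)[C@@H](C)[C@@H](OC(C)=O)[C@@H]2O[C@H]12 | intermediate
24 | γ-lactone primary alcohol | OC[C@]1(C)[C@@H]([C@@H](OC(C)=O)[C@@]3(O)[C@H](/C=C(CO[Si](c4ccccc4)(c4ccccc4)C(C)(C)C)\C=C/Br)OC(=O)[C@@H]3C)[C@@H](C)[C@@H](OC(C)=O)[C@@H]2O[C@H]12 | intermediate
25 | γ-lactone C2 aldehyde | O=C[C@]1(C)[C@@H]([C@@H](OC(C)=O)[C@@]3(O)[C@H](/C=C(CO[Si](c4ccccc4)(c4ccccc4)C(C)(C)C)\C=C/Br)OC(=O)[C@@H]3C)[C@@H](C)[C@@H](OC(C)=O)[C@@H]2O[C@H]12 | intermediate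
26 | 16-O-TBDPS derivative of the target | CC(=O)O[C@@H]1[C@H](C)[C@@H]2[C@@H](OC(C)=O)[C@@]3(O)[C@H](/C=C(CO[Si](c4ccccc4)(c4ccccc4)C(C)(C)C)\C=C/[C@H](O)[C@@]2(C)[C@H]2O[C@@H]12)OC(=O)[C@@H]3C | intermediate
27 | target | CC(=O)O[C@@H]1[C@H](C)[C@@H]2[C@@H](OC(C)=O)[C@@]3(O)[C@H](/C=C(CO)\C=C/[C@H](O)[C@@]2(C)[C@H]2O[C@@H]12)OC(=O)[C@@H]3C | target

## Totals and risks

- **Total steps:** 23.
- **Longest linear sequence:** 19 (steps 1–14 and 19–23, from benzoic acid). The linchpin branch is 4 steps (15–18).

**Three steps most likely to fail**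

1. **Step 3, desymmetrizing epoxidation** (unprecedented substrate class; enantioselectivity and mono- versus bis-epoxidation are uncertain). Fallback: oxidize the TBS ether of 3 to the prochiral 4-methyl-4-(silyloxymethyl)cyclohexa-2,5-dienone and desymmetrize it by rhodium/chiral-diene conjugate vinylation (sets C1 and C10). The epoxide is then added later by achiral vanadium epoxidation directed by the free C2 CH2OH.
2. **Step 22, NHK macrocyclization** (strained trans-fused ten-membered Z,Z-diene, hindered neopentyl aldehyde, uncertain C2 selectivity). Fallback: change the ring-closing bond. Add a vinyl group to the C2 aldehyde, carry a 2-substituted 1,3-diene at C5, and close C3=C4 by ring-closing metathesis; if C2 is wrong, correct it by oxidation to the enone and reagent-controlled (CBS) reduction.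
3. **Step 7, kinetic protonation at C11** (the cis 10,11 product is contra-thermodynamic and must survive as a ketone α-stereocenter until step 12). Fallback: introduce C20 as an exocyclic methylene (Mannich methylenation of the C11 enolate) and deliver hydrogen to the α-face by hydroxyl-directed homogeneous hydrogenation from the free C2 CH2OH.

The C7 selectivity in step 19 is the next weakest point. If it fails, the same change of approach applies: oxidize C7 to the dienyl ketone and reduce with a CBS catalyst before lactonization.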